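All runs stem from a simulated flask on assumed constants.

We start with a subtraction on the earlier beta run, and then ask what the charge in each new flask gives.

| setting | beta | noon | winter | summer |
|---|---|---|---|---|
| L | 0.70 M | 0.50 M | 1.0 M | 2.0 M |
| remark | run made earlier |  |  |  |
| time |  | 15 min | 15 min | 15 min |

- beta (time / min: Q / %, L / %): 0.833: 14.0, 28.0; 1.33: 18.8, 25.1; 2.50: 28.6, 21.4; 4.00: 35.3, 18.0; 6.00: 41.3, 13.4; 10.0: 45.6, 9.8

(readings scatter by 0.3 percentage points)

- what is said of Q includes J
- J is a solid; its amount is given per volume of the solution
- steps thought possible: L <-> Q; Q <-> X; X <-> Z; Z <-> L; J <-> Q; Q -> G; L <-> E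
- "hardly changes" means that all values lie within two and a half points (for a concentration: within two and a half percent of the largest)

* amount of Q at the end, in percent of the L charged for noon, winter, summer, in this order
* the shape of the row from first to last (rises, then falls / falls all the way / falls, then rises / rises all the way / hardly changes)

At 0.833 min the beta run holds 28.0% as L and 14.0% as Q, so 58.0% of its charge is in neither form. We take that part at so early a reading to be E, and assume that L and E keep their ratio as a fast pre-equilibrium. The fraction left as L, out of what has not become Q, is then the free share, 32.6%. Dividing an L reading by the free share gives the reserve, the fraction of the charge still in L and E together. For the beta run at 10.0 min that is 30.1%, beside 45.6% as Q. We expect the row to rise if J forms at the larger charges.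

The forecast gives 47%, 50% and 57%, a row that rises all the way, on the ground that “higher charges drain more material into J”.

The flasks give 36.4%, 55.7% and 68.4%, a row that rises all the way, as the forecast said.

    L ⇌ Q (K = 3.70, k = 0.00850 /s)
    Q ⇌ X (K = 1.10, k = 5.30 × 10⁻⁴ /s)
    X ⇌ Z (K = 0.940, k = 0.0100 /s)
    Z ⇌ L (k = 4.60 × 10⁻⁴ /s)
    J ⇌ Q, rate k5*(cs5 - [Q]) while solid is left; crystals form when [Q] > cs5 (solubility = 0.210 M, k = 0.0780 /s)
    Q → G (k = 4.00 × 10⁻⁵ /s)
    L ⇌ E (K = 1.90, k = 0.180 /s)

At 15.0 min J, which is counted in Q, stands at 0% at noon, 34.7% in winter and 57.7% in summer. The free share turns the summer L of 4.16% into a reserve of 12.8%, where L and E together stand at 12.2%. The noon L of 10.0% becomes a reserve of 30.7%, where L and E together stand at 29.2%.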